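**Retrosynthetic overview**
1. Target ⇐ ester hydrolysis ⇐ B-alkyl Suzuki union (bond between the side-chain CH2CH2 and the first trisubstituted alkene) of a 5-vinyl-oxane acrylate (ring fragment) with an (E,E)-C14 iodotrienol (chain fragment).
2. Ring fragment ⇐ key step: radical 6-exo cyclization that forms C2–C3 of the oxane from a primary alkyl iodide onto an O-tethered β-alkoxy-methacrylate, ended by cobalt-mediated dehydrogenation. One operation closes the ring, sets C2 trans to C5 and unveils the acrylate.
3. Cyclization precursor ⇐ formate olefination ⇐ alkoxy-radical fragmentation of a 5-vinyl lactol ⇐ copper-catalysed asymmetric allylic alkylation (sets C5).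
4. Chain fragment ⇐ two zirconium-catalysed methylalumination/iodination cycles and one Negishi coupling, starting from an asymmetric isopropenyl addition to pent-4-ynal (sets the carbinol).
5. Ring order: there is only one ring (the oxane); it is formed in the key radical step.

Assumption: in the two catalyst-controlled steps (2 and 7) the ligand antipode that gives the drawn configuration is used (sense confirmed by Mosher analysis on the first batch), and all starting materials are bought.

**Step 1**
Reactants: 1 (2E)-1,4-dibromobut-2-ene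
Product: 2 1-({[(2E)-4-bromobut-2-en-1-yl]oxy}methyl)-4-methoxybenzene
Conditions: PMBOH (1 equiv), NaH (1 equiv), THF, 0 °C; then added to 1 (3 equiv), THF, 0 → 23 °C
Reagents that add atoms: 4-methoxybenzyl alcohol, COc1ccc(CO)cc1
Why: Williamson ether synthesis; the sodium alkoxide displaces one allylic bromide of the excess symmetrical dibromide and the E-alkene is untouched.

**Step 2**
Reactants: 2 1-({[(2E)-4-bromobut-2-en-1-yl]oxy}methyl)-4-methoxybenzene; 3 2-(2-bromoethyl)-1,3-dioxolane
Product: 5 2-[(3R)-3-{[(4-methoxyphenyl)methoxy]methyl}pent-4-en-1-yl]-1,3-dioxolane, via Grignard reagent 4 (not isolated)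
Conditions: 3, Mg, THF/Et2O, 25 °C; then 2, CuBr·SMe2 (2 mol %), Taniaphos (2.5 mol %), CH2Cl2, −78 °C, slow addition
Reagents that add atoms: none
Why: Copper-catalysed asymmetric allylic alkylation (Feringa type); the alkylcopper attacks the γ-carbon (SN2') of the E-allylic bromide, which gives the branched terminal alkene and sets the C5 stereocentre by catalyst control (about 90–95 % ee expected for a primary alkyl Grignard reagent).

**Step 3**
Reactants: 5 2-[(3R)-3-{[(4-methoxyphenyl)methoxy]methyl}pent-4-en-1-yl]-1,3-dioxolane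
Product: 6 (5R)-5-ethenyloxan-2-ol (anomer mixture)
Conditions: TFA/CH2Cl2/H2O (10:10:1), 0 → 23 °C; NaHCO3 work-up
Reagents that add atoms: water, O
Why: Acidolysis cleaves the PMB ether and hydrolyses the dioxolane, and the freed 5-hydroxy aldehyde closes to the six-membered lactol; the stereocentre is not involved.

**Step 4**
Reactants: 6 (5R)-5-ethenyloxan-2-ol
Product: 7 (2R)-2-(2-iodoethyl)but-3-en-1-yl formate
Conditions: PhI(OAc)2 (1.2 equiv), I2 (1.0 equiv), CH2Cl2, visible light, 23 °C
Reagents that add atoms: iodine, II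
Why: Suárez alkoxy-radical fragmentation; the anomeric hypoiodite gives an alkoxy radical whose β-scission breaks the C2–C3 bond, leaving the old lactol carbon as a formate on oxygen and a primary radical that is trapped by iodine.

**Step 5**
Reactants: 7 (2R)-2-(2-iodoethyl)but-3-en-1-yl formate; 8 methyl 2-bromopropanoate
Product: 11 methyl (2E)-3-{[(2R)-2-(2-iodoethyl)but-3-en-1-yl]oxy}-2-methylprop-2-enoate (E major; the E/Z mixture is used), via phosphonium bromide 9 (not isolated), via phosphorus ylide 10 (not isolated)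
Conditions: 8, PPh3, toluene, 90 °C; KOtBu (1 equiv), 0 °C; then 7, toluene, 80 °C
Reagents that add atoms: none
Why: Wittig olefination of a formate ester by a stabilised ylide gives the β-alkoxy-methacrylate; the fully substituted ylide carbon is a poor nucleophile toward the primary iodide.

**Step 6 (key step)**
Reactants: 11 methyl (2E)-3-{[(2R)-2-(2-iodoethyl)but-3-en-1-yl]oxy}-2-methylprop-2-enoate
Product: 12 methyl 2-[(2R,5R)-5-ethenyloxan-2-yl]prop-2-enoate
Conditions: Co(dmgH)2(py)(SnPh3) (15 mol %; dmgH = dimethylglyoximate), iPr2NEt (1.5 equiv), MeCN (0.02 M), blue LEDs, 23 °C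
Reagents that add atoms: none
Why: Proposed new method: the alkylcobaloxime formed from the primary iodide is photolysed to the C3 radical, which closes 6-exo onto the O-bearing carbon of the polarity-matched β-alkoxy-methacrylate through a chair transition state with the vinyl group and the acrylate arm both equatorial (hence 2,5-trans, estimated dr about 5–10:1), and the resulting tertiary α-ester radical is dehydrogenated at its methyl group by the divalent cobalt complex (the less hindered site, as in catalytic chain transfer of methacrylates) to give the 2-substituted acrylate directly; the closest known reaction types are the cobaloxime-catalysed Heck-type radical cyclization of alkyl iodides (cyclization–dehydrocobaltation) and the β-alkoxyacrylate 6-exo radical cyclization.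

**Step 7**
Reactants: 13 pent-4-ynal; 14 2-bromoprop-1-ene
Product: 16 (3R)-2-methylhept-1-en-6-yn-3-ol, via silyl ether 15 (not isolated)
Conditions: CrCl2 (10 mol %), Kishi sulfonamide ligand N-{2-[4-(propan-2-yl)-4,5-dihydro-1,3-oxazol-2-yl]-6-methylphenyl}methanesulfonamide (11 mol %), Et3N (20 mol %), NiCl2(dmp) (2 mol %; dmp = 2,9-dimethyl-1,10-phenanthroline), Mn (2 equiv), Me3SiCl (2 equiv), MeCN, 23 °C; then 1 M HCl, THF
Reagents that add atoms: none
Why: Catalytic asymmetric Nozaki–Hiyama–Kishi alkenylation; the alkenylchromium species adds to the aldehyde inside the chiral sulfonamide–chromium complex, which sets the (R)-carbinol, while Mn and Me3SiCl turn the chromium over and the silyl ether is cleaved on acidic work-up.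

**Step 8**
Reactants: 16 (3R)-2-methylhept-1-en-6-yn-3-ol
Product: 18 (3R,6E)-7-iodo-2,6-dimethylhepta-1,6-dien-3-ol, via alkenylalane 17 (not isolated)
Conditions: AlMe3 (3.5 equiv), Cp2ZrCl2 (0.25 equiv), CH2Cl2, 0 → 23 °C; then I2, THF, −30 → 0 °C
Reagents that add atoms: trimethylaluminium, C[Al](C)C; iodine, II
Why: Negishi zirconium-catalysed methylalumination (syn addition, methyl to the internal alkyne carbon) and iodinolysis with retention give the E-iodoalkene (>98 % E); the alcohol rides through as its aluminium alkoxide and the 1,1-disubstituted alkene is inert.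

**Step 9**
Reactants: 18 (3R,6E)-7-iodo-2,6-dimethylhepta-1,6-dien-3-ol; 19 (4-bromobut-1-yn-1-yl)trimethylsilane
Product: 22 (3R,6E)-2,6-dimethylundeca-1,6-dien-10-yn-3-ol, via alkylzinc bromide 20 (not isolated), via silylated dienyne 21 (not isolated)
Conditions: 19, Zn dust, I2 (5 mol %), DMA, 80 °C; then 18, Pd(dppf)Cl2 (5 mol %), THF, 50 °C (2.2 equiv of 20); then MeOH, K2CO3, 23 °C
Reagents that add atoms: none
Why: Negishi sp3–sp2 cross-coupling with retention of the E-alkene, followed in the same flask by carbonate-mediated methanolysis of the alkynyl C–Si bond.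

**Step 10**
Reactants: 22 (3R,6E)-2,6-dimethylundeca-1,6-dien-10-yn-3-ol
Product: 24 (3R,6E,10E)-11-iodo-2,6,10-trimethylundeca-1,6,10-trien-3-ol, via alkenylalane 23 (not isolated)
Conditions: AlMe3 (3.5 equiv), Cp2ZrCl2 (0.25 equiv), CH2Cl2, 0 → 23 °C; then I2, THF, −30 → 0 °C
Reagents that add atoms: trimethylaluminium, C[Al](C)C; iodine, II
Why: Second Negishi methylalumination–iodination; syn carbometallation of the terminal alkyne sets the second E-trisubstituted alkene as its iodide.

**Step 11**
Reactants: 12 methyl 2-[(2R,5R)-5-ethenyloxan-2-yl]prop-2-enoate; 24 (3R,6E,10E)-11-iodo-2,6,10-trimethylundeca-1,6,10-trien-3-ol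
Product: 26 methyl 2-[(2R,5S)-5-[(3E,7E,11R)-11-hydroxy-4,8,12-trimethyltrideca-3,7,12-trien-1-yl]oxan-2-yl]prop-2-enoate, via alkylborane 25 (not isolated)
Conditions: 12, 9-BBN-H (1.1 equiv), THF, 0 → 23 °C; then 24, Pd(dppf)Cl2 (5 mol %), AsPh3 (10 mol %), Cs2CO3 (3 equiv), DMF/H2O, 23 °C
Reagents that add atoms: none
Why: Anti-Markovnikov hydroboration of the monosubstituted vinyl group (the electron-poor acrylate reacts much more slowly with 9-BBN) and B-alkyl Suzuki–Miyaura coupling with retention of alkene geometry; no stereocentre is touched and the free alcohol is tolerated.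

**Step 12**
Reactants: 26 methyl 2-[(2R,5S)-5-[(3E,7E,11R)-11-hydroxy-4,8,12-trimethyltrideca-3,7,12-trien-1-yl]oxan-2-yl]prop-2-enoate
Product: 27 2-[(2R,5S)-5-[(3E,7E,11R)-11-hydroxy-4,8,12-trimethyltrideca-3,7,12-trien-1-yl]oxan-2-yl]prop-2-enoic acid
Conditions: LiOH (3 equiv), THF/H2O (3:1), 23 °C; then 1 M HCl to pH 3
Reagents that add atoms: lithium hydroxide, [Li+].[OH-]
Why: Saponification of the methyl ester; C2 sits at a cross-conjugated, non-acidic position, so neither epimerisation nor alkene migration is expected.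

**Compound list**
1 | (2E)-1,4-dibromobut-2-ene | BrC/C=C/CBr | starting material
2 | 1-({[(2E)-4-bromobut-2-en-1-yl]oxy}methyl)-4-methoxybenzene | COc1ccc(COC/C=C/CBr)cc1 | intermediate
3 | 2-(2-bromoethyl)-1,3-dioxolane | BrCCC1OCCO1 | starting material
4 | [2-(1,3-dioxolan-2-yl)ethyl]magnesium bromide | Br[Mg]CCC1OCCO1 | intermediate
5 | 2-[(3R)-3-{[(4-methoxyphenyl)methoxy]methyl}pent-4-en-1-yl]-1,3-dioxolane | C=C[C@H](COCc1ccc(OC)cc1)CCC1OCCO1 | intermediate
6 | (5R)-5-ethenyloxan-2-ol (anomer mixture) | C=C[C@H]1CCC(O)OC1 | intermediate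
7 | (2R)-2-(2-iodoethyl)but-3-en-1-yl formate | C=C[C@H](COC=O)CCI | intermediate
8 | methyl 2-bromopropanoate (racemic) | CC(Br)C(=O)OC | starting material
9 | (1-methoxy-1-oxopropan-2-yl)triphenylphosphanium bromide | COC(=O)C(C)[P+](c1ccccc1)(c1ccccc1)c1ccccc1.[Br-] | intermediate
10 | methyl 2-(triphenyl-λ5-phosphanylidene)propanoate | COC(=O)C(C)=P(c1ccccc1)(c1ccccc1)c1ccccc1 | intermediate
11 | methyl (2E)-3-{[(2R)-2-(2-iodoethyl)but-3-en-1-yl]oxy}-2-methylprop-2-enoate | C=C[C@H](CO/C=C(\C)C(=O)OC)CCI | intermediate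
12 | methyl 2-[(2R,5R)-5-ethenyloxan-2-yl]prop-2-enoate | C=C[C@H]1CC[C@H](C(=C)C(=O)OC)OC1 | intermediate
13 | pent-4-ynal | C#CCCC=O | starting material
14 | 2-bromoprop-1-ene | C=C(C)Br | starting material
15 | trimethyl{[(3R)-2-methylhept-1-en-6-yn-3-yl]oxy}silane | C=C(C)[C@H](O[Si](C)(C)C)CCC#C | intermediate
16 | (3R)-2-methylhept-1-en-6-yn-3-ol | C=C(C)[C@H](O)CCC#C | intermediate
17 | {(1E,5R)-5-[(dimethylalumanyl)oxy]-2,6-dimethylhepta-1,6-dien-1-yl}dimethylalumane | C=C(C)[C@H](O[Al](C)C)CC/C(C)=C/[Al](C)C | intermediate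
18 | (3R,6E)-7-iodo-2,6-dimethylhepta-1,6-dien-3-ol | C=C(C)[C@H](O)CC/C(C)=C/I | intermediate
19 | (4-bromobut-1-yn-1-yl)trimethylsilane | C[Si](C)(C)C#CCCBr | starting material
20 | [4-(trimethylsilyl)but-3-yn-1-yl]zinc bromide | C[Si](C)(C)C#CCC[Zn]Br | intermediate
21 | (3R,6E)-2,6-dimethyl-11-(trimethylsilyl)undeca-1,6-dien-10-yn-3-ol | C=C(C)[C@H](O)CC/C(C)=C/CCC#C[Si](C)(C)C | intermediate
22 | (3R,6E)-2,6-dimethylundeca-1,6-dien-10-yn-3-ol | C=C(C)[C@H](O)CC/C(C)=C/CCC#C | intermediate
23 | {(1E,5E,9R)-9-[(dimethylalumanyl)oxy]-2,6,10-trimethylundeca-1,5,10-trien-1-yl}dimethylalumane | C=C(C)[C@H](O[Al](C)C)CC/C(C)=C/CC/C(C)=C/[Al](C)C | intermediate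
24 | (3R,6E,10E)-11-iodo-2,6,10-trimethylundeca-1,6,10-trien-3-ol | C=C(C)[C@H](O)CC/C(C)=C/CC/C(C)=C/I | intermediate
25 | methyl 2-[(2R,5S)-5-[2-(9-borabicyclo[3.3.1]nonan-9-yl)ethyl]oxan-2-yl]prop-2-enoate | C=C(C(=O)OC)[C@H]1CC[C@H](CCB2C3CCCC2CCC3)CO1 | intermediate
26 | methyl 2-[(2R,5S)-5-[(3E,7E,11R)-11-hydroxy-4,8,12-trimethyltrideca-3,7,12-trien-1-yl]oxan-2-yl]prop-2-enoate | C=C(C)[C@H](O)CC/C(C)=C/CC/C(C)=C/CC[C@H]1CC[C@H](C(=C)C(=O)OC)OC1 | intermediate
27 | 2-[(2R,5S)-5-[(3E,7E,11R)-11-hydroxy-4,8,12-trimethyltrideca-3,7,12-trien-1-yl]oxan-2-yl]prop-2-enoic acid | C=C(C)[C@H](O)CC/C(C)=C/CC/C(C)=C/CC[C@H]1CC[C@H](C(=C)C(=O)O)OC1 | target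

**Step count**
Total: 12 steps. Longest linear sequence: 8 steps (steps 1–6, 11, 12); the chain fragment (steps 7–10) is made in parallel.

**Three steps most likely to fail**

Step 6 (key cyclization: early dehydrocobaltation of the uncyclized radical, wrong-site dehydrogenation or modest dr). The fallback sets out from 7 and comes back at 12, and separates ring closure from acrylate formation. Wittig olefination of 7 with commercial methyl (triphenyl-λ5-phosphanylidene)acetate (toluene, 80 °C) gives methyl (2E)-3-{[(2R)-2-(2-iodoethyl)but-3-en-1-yl]oxy}prop-2-enoate F1. Reductive 6-exo β-alkoxyacrylate radical cyclization (Bu3SnH by syringe pump, AIBN, benzene, 80 °C, 0.01 M) gives methyl 2-[(2R,5R)-5-ethenyloxan-2-yl]acetate F2 through the same chair transition state. Its lithium enolate (LDA, THF, −78 °C) is treated with dimethylmethylideneammonium iodide to give methyl 3-(dimethylamino)-2-[(2R,5R)-5-ethenyloxan-2-yl]propanoate F3. Quaternisation with MeI gives 3-methoxy-N,N,N-trimethyl-3-oxo-2-[(2R,5R)-5-ethenyloxan-2-yl]propan-1-aminium iodide F4, and DBU eliminates trimethylamine to return 12.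

Step 5 (olefination of a formate in the presence of a primary iodide; ylide alkylation or low conversion). The fallback sets out from 7 and comes back at 11, and makes the enol ether by C–O bond formation instead of olefination. Acid-catalysed methanolysis of the formate (HCl cat., MeOH, 0 °C; kept free of base, because a 4-iodo alcohol closes to a tetrahydrofuran) gives (2R)-2-(2-iodoethyl)but-3-en-1-ol F5. Mitsunobu O-alkylation of the enol form of methyl 2-methyl-3-oxopropanoate with F5 (PPh3, DIAD, THF, 0 °C) then gives 11.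

Step 7 (enantioselectivity of the catalytic alkenylation with a small alkynyl aldehyde). The fallback sets out from 13 and comes back at 16, and sets the carbinol by reduction instead of addition. Commercial prop-1-en-2-ylmagnesium bromide (THF, −78 °C; NH4Cl work-up) gives racemic 2-methylhept-1-en-6-yn-3-ol F6. Dess–Martin periodinane (CH2Cl2, NaHCO3) gives 2-methylhept-1-en-6-yn-3-one F7. Corey–Bakshi–Shibata reduction ((S)-Me-CBS oxazaborolidine 10 mol %, catecholborane, toluene, −78 °C; the alkenyl group acts as the large substituent) returns (R)-configured 16.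

**Further compounds**
F1 | step 6 | methyl (2E)-3-{[(2R)-2-(2-iodoethyl)but-3-en-1-yl]oxy}prop-2-enoate | C=C[C@H](CO/C=C/C(=O)OC)CCI
F2 | step 6 | methyl 2-[(2R,5R)-5-ethenyloxan-2-yl]acetate | C=C[C@H]1CC[C@H](CC(=O)OC)OC1
F3 | step 6 | methyl 3-(dimethylamino)-2-[(2R,5R)-5-ethenyloxan-2-yl]propanoate | C=C[C@H]1CC[C@H](C(CN(C)C)C(=O)OC)OC1
F4 | step 6 | 3-methoxy-N,N,N-trimethyl-3-oxo-2-[(2R,5R)-5-ethenyloxan-2-yl]propan-1-aminium iodide | C=C[C@H]1CC[C@H](C(C[N+](C)(C)C)C(=O)OC)OC1.[I-]
F5 | step 5 | (2R)-2-(2-iodoethyl)but-3-en-1-ol | C=C[C@H](CO)CCI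
F6 | step 7 | 2-methylhept-1-en-6-yn-3-ol (racemic) | C=C(C)C(O)CCC#C
F7 | step 7 | 2-methylhept-1-en-6-yn-3-one | C=C(C)C(=O)CCC#C
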